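Assumption: ring A and ring C atoms carry their flavone numbers (O1, C2 to C8a) in every intermediate, including the open chain and the pyrone. On that basis precursor 7 and flavone 10 were checked atom by atom; they are isomers (C17H14O6) and need no structural correction. The 4-hydroxyl of 7 is left free because the magnesium-templated fold is precedented for the free hydroxypyrone.

## Structural features

The target is a flavone: a benzene ring A fused through C4a–C8a to a 4-pyranone ring C (together a 4H-chromen-4-one), with a 2,4-dimethoxyphenyl ring B attached to C2 by the single C2–C1' bond. It has no stereocentre, so no stereocentres stand next to each other and the whole problem is one of regiochemistry. Ring A is substituted at every position but C6: a free hydroxyl on C5 that is hydrogen-bonded to the C4 carbonyl, methoxyls on C7 and C8, and the ring oxygen O1 on C8a. The fragile points are the 5,8-dioxygenated ring A, which becomes an easily oxidised hydroquinone once both oxygens are free, the pyranone ring, which hot aqueous base opens at C2, and, among the intermediates, the conjugated ynone. The real difficulty is to tell four oxygens on one benzene ring apart (one free, two methylated, one in the heterocycle) and to place the oxygen on C8, which lies outside the alternating pattern. The key step exploits that the oxygens on C5, C7 and C8a alternate with the oxygen-free C6, C8 and C4a, and that this alternation continues through the C4 carbonyl and C3 to the oxygen-bearing C2. The nine carbons from C8a round ring A to C2 are therefore a folded poly-β-carbonyl chain capped by ring B. The endgame uses two further features: chelation makes the C5 hydroxyl the least reactive phenol, and C8 is para to C5.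

## Logic of the disconnections

**14 ⇒ 13.** The O–CH3 bond on the C8 oxygen is cut first. In 13 that oxygen is the only phenol not tied to the C4 carbonyl, so the cut removes a methyl group without creating a selectivity problem that chelation does not already solve. The forward step must alkylate once, at O8 only, and must keep the hydroquinone ring of 13 away from air while it is in base.

**13 ⇒ 11.** The C8–O bond is cut, because C8 carries the one oxygen outside the alternating pattern and it lies para to the C5 hydroxyl. Removing it gives 11, whose ring A shows the pure C5/C7/C8a pattern. The forward step must hydroxylate an aromatic C–H para to a phenolate and leave ring B, the C2–C3 double bond and C6 alone; it passes through 12.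

**11 ⇒ 10.** The O–CH3 bond on the C7 oxygen is cut, which leads back to 10, whose ring A derives from a symmetric triol. The methyl group is put on before the oxidation because a capped O7 leaves the C5 phenolate as the only one, and that phenolate points the oxidant at C8; a free O7 phenolate would also activate C6. The methyl group is not carried through the fold as an ether on the hydroxyl of 5, because the fold is precedented for the free hydroxyl. The forward step must methylate the unchelated, more acidic O7 and spare O5.

**10 ⇒ 7.** Both C4a–C8a and O1–C2 are cut. This opens rings A and C at once and unfolds C8a–C8–C7–C6–C5–C4a–C4–C3–C2 into one chain ending at ring B. In 7 the chain is stored with C8a as a lactone carbonyl, the C5 oxygen as the lactone ring oxygen, the C7 oxygen as an enol and C2/C3 as an alkyne. Because 7 is an isomer of 10, the fold needs neither oxidant nor dehydrating agent. The gain is the largest of the route: a bicyclic heteroaromatic becomes a monocyclic pyrone with a linear side chain. The demand is equally large. The lactone must open to 8, C4a must attack C8a in preference to the aldol mode, and one ortho oxygen of 9 must add to C2 and not to C3. Magnesium chelation and the symmetry of 9 are relied on for this.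

**7 ⇒ 5 + 4.** The C4–C4a bond is cut, between the side-chain methylene and the ketone carbon. This divides 7 into 5, which is commercial and holds C4a to C8a with all three oxygens, and 4, which holds C4, C3, C2 and ring B. The forward step needs a carbanion on the methyl carbon of 5 despite its acidic hydroxyl (hence 6). It also needs an acyl donor that reacts at the carbonyl carbon, not at the triple bond, and that does not release the ynone while 6 is still present.

**4 ⇒ 3.** The amide C–N bond is cut to reveal the acid. This costs one step but gives an acyl donor that stops at the ketone stage. The forward step must activate an alkynoic acid without adding the amine or the activator across the triple bond.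

**3 ⇒ 1 + 2.** The bond between the aryl carbon (later C1') and the alkyne carbon (later C2) is cut, which leaves two commercial compounds. The forward coupling must run cold enough that the product keeps its carboxyl group.

## Other disconnections considered

Alternative 1: The cut takes ring C apart at C4a–C4, C4–C3 and O1–C2, so the flavone comes from three pieces: 2-iodo-3,5,6-trimethoxyphenol A1, CO and 1-ethynyl-2,4-dimethoxybenzene A2.
- **Forward key step:** PdCl2(PPh3)2 in diethylamine (the divalent palladium complex is reduced to zerovalent palladium in the flask) would insert into the C–I bond of A1, take up CO and transfer the acyl group to A2. The amine would then carry the ortho-hydroxyaryl ynone through an enaminone to 2-(2,4-dimethoxyphenyl)-5,7,8-trimethoxy-4H-chromen-4-one A3. Cleavage of the chelated 5-methyl ether of A3 with BCl3 would give 14.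
- **In its favour:** three bonds form in one step, every ring A oxygen including that on C8 is in place before ring C exists, no late C–H oxidation is needed, and only one step separates A3 from the target. The enaminone pathway also closes the six-membered ring cleanly.
- **Against it here:** A1 is not commercial and carries the whole regiochemical problem of ring A (four differentiated oxygens and an iodine on one benzene), so the difficulty is moved into an arene synthesis rather than removed. Oxidative addition and CO insertion at a C–I bond flanked by a hydroxyl and a methoxyl on a very electron-rich ring are expected to be slow, so direct, non-carbonylative coupling to a benzofuran would compete. CO gas must be handled.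
- **Comparison:** on structure it ignores the polyketide pattern but sets the C8 oxygen early, which is better than the Elbs step of the chosen plan. On mechanism it is a palladium cascade against a base-mediated fold, and the two are about equally well founded. On step economy its key step and endgame are better, but the overall count depends on the preparation of A1, which would probably cost about what the endgame saves.

Alternative 2: The cut is the O1–C8a bond alone; ring A arrives as the hydroquinone diketone 1-(3,6-dihydroxy-2,4-dimethoxyphenyl)-3-(2,4-dimethoxyphenyl)propane-1,3-dione A4.
- **Forward key step:** Ag2O would oxidise A4 to the acylquinone 2-[3-(2,4-dimethoxyphenyl)-3-oxopropanoyl]-3,5-dimethoxycyclohexa-2,5-diene-1,4-dione A5. Its methoxyl next to the acyl group is a vinylogous ester, so the enol oxygen of the diketone would add to that carbon (6-endo-trig) and methanol would leave. This gives 2-(2,4-dimethoxyphenyl)-7-methoxy-4H-chromene-4,5,8-trione A6. Reduction of A6 (Na2S2O4) would give 13, and step 7 would finish.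
- **In its favour:** the C8 oxygen is present from the start as a quinone carbonyl, so no Elbs oxidation is needed, which is better than the chosen plan. Only one methoxyl is within reach of the enol, so the closure is regiochemically unambiguous. The C5 and C8 oxygens emerge free and already distinguished from the C7 methoxyl, and the route joins the chosen one at 13, so the last step is equal.
- **Against it here:** A4 is a pentasubstituted benzene that needs its own multi-step synthesis (an acetophenone of that pattern plus a Baker–Venkataraman chain extension). Acylquinones such as A5 are strongly electrophilic, so the unsubstituted C6 could take up water, methanol or a second enol, and the central carbon of the diketone is a competing C-nucleophile. Oxidation followed by reduction is a redox detour.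
- **Comparison:** on mechanism, addition–elimination on a quinone is as sound as the Claisen/oxa-Michael cascade, but it forms one bond and one ring where the chosen step forms two and two. On step economy, the shorter endgame is likely outweighed by the longer route to A4.

Alternative 3: The cut runs through O1–C8a, C4–C4a and O1–C2. Ring A is supplied as an aryne released by CsF from 3,5-dimethoxy-2-(trimethylsilyl)phenyl trifluoromethanesulfonate A7; C2, C3, C4 and ring B come from acid 3, which the chosen route makes in step 1.
- **Forward key step:** the carboxylate of 3 would add to the aryne carbon remote from the flanking methoxyl. The aryl anion next to that methoxyl would take the acyl carbon, a net insertion into the C–O bond, and the phenoxide would close 6-endo-dig onto the ynone to give 2-(2,4-dimethoxyphenyl)-5,7-dimethoxy-4H-chromen-4-one A8. BCl3 would then cleave the chelated 5-methyl ether of A8 to 11, after which steps 6 and 7 follow.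
- **In its favour:** three bonds and ring C form in one step from an intermediate already in hand. The aryne methoxyl directs the addition to the C5/C7 pattern, the aprotic medium favours six-membered closure, and the C7 methoxyl is already in place. The longest linear sequence would be five steps against seven, which is better.
- **Against it here:** A7 needs about three steps of its own from a dimethoxyphenol. Proton transfer to the aryl anion would give an aryl ester in place of the ketone, and a second aryne could arylate the phenoxide. One extra demethylation is needed. The C8 oxygen would still come from the same Elbs oxidation, so the weakest step of the chosen plan is not avoided.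
- **Comparison:** on structure both plans build the same C5/C7 pattern and add the C8 oxygen late, so they are equal. On mechanism the aryne insertion has more competing channels than the magnesium-templated fold. On step economy the alternative is better in linear count and about equal in total operations.

Key step: step 4

## Route

Step 1
Reactants: 1 1-iodo-2,4-dimethoxybenzene; 2 propiolic acid (prop-2-ynoic acid)
Product: 3 3-(2,4-dimethoxyphenyl)prop-2-ynoic acid
Conditions: Pd(PPh3)4 (cat.), DBU (2.4 equiv.), DMSO, 35 °C; then aq. HCl
Reagents that add atoms: none
Why: Copper-free Sonogashira coupling: zerovalent palladium inserts into the C–I bond and the DBU propiolate is transferred and reductively eliminated. At 35 °C the arylpropiolate salt should keep its CO2, and without copper there is no alkyne homocoupling or copper-mediated decarboxylation.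

Step 2
Reactants: 3 3-(2,4-dimethoxyphenyl)prop-2-ynoic acid
Product: 4 3-(2,4-dimethoxyphenyl)-N-methoxy-N-methylprop-2-ynamide
Conditions: MeNH(OMe)·HCl, DCC, Et3N, DMAP (cat.), CH2Cl2, 0 °C → rt
Reagents that add atoms: N,O-dimethylhydroxylamine hydrochloride, CNOC.Cl
Why: Carbodiimide amidation to the Weinreb amide: the activated ester of 3 is intercepted by the weakly basic N,O-dimethylhydroxylamine, which is too poor a Michael donor to add to the aryl-capped triple bond under these conditions.

Step 3
Reactants: 5 4-hydroxy-6-methyl-2H-pyran-2-one; 4 3-(2,4-dimethoxyphenyl)-N-methoxy-N-methylprop-2-ynamide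
Product: 7 6-[4-(2,4-dimethoxyphenyl)-2-oxobut-3-yn-1-yl]-4-hydroxy-2H-pyran-2-one, via pyrone dilithium dianion 6 (not isolated)
Conditions: LiN(i-Pr)2 (2.1 equiv.), THF, −78 → −20 °C; then 4, −78 → −20 °C; poured into cold aq. HCl
Reagents that add atoms: none
Why: Claisen-type C-acylation of the O,C-dianion of a 4-hydroxy-6-methyl-2-pyrone at its methyl carbon, the most basic site once the hydroxyl is ionised, by a Weinreb amide. The lithium-chelated tetrahedral adduct keeps the ynone masked until the quench, so neither 6 nor the amines meet a free Michael acceptor, and the inverse acidic quench protonates the amines before the ketone is released.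

Step 4
Reactants: 7 6-[4-(2,4-dimethoxyphenyl)-2-oxobut-3-yn-1-yl]-4-hydroxy-2H-pyran-2-one
Product: 10 2-(2,4-dimethoxyphenyl)-5,7-dihydroxy-4H-chromen-4-one, via triketo ester 8 (not isolated), via acylphloroglucinol ynone 9 (not isolated)
Conditions: Mg(OMe)2 (6 equiv.), MeOH, reflux; then 2 M aq. HCl, rt
Reagents that add atoms: none
Why: Methoxide from Mg(OMe)2 attacks the lactone carbonyl of 7 (the future C8a), the ring opens, the C5 oxygen is freed and the magnesium polyenolate of triketo ester 8 results. The carbanion at C4a, held between the C4 and C5 carbonyls in a magnesium β-diketonate, attacks the ester carbon in a 6-exo-trig Claisen condensation that forms C4a–C8a and closes ring A; loss of methoxide and enolisation give the symmetric acylphloroglucinol 9. An ortho phenoxide of 9 then adds to the β-carbon of the ynone in a 6-endo-dig oxa-Michael addition that forms O1–C2 and closes ring C. If methoxide adds to the alkyne first, the phenoxide closes by addition–elimination on the β-methoxy enone, so both paths converge on 10 and the acidic finish completes the closure. The closest known reactions are the Mg(OMe)2-induced conversion of 6-(2-oxoalkyl)-4-hydroxy-2-pyrones into acylphloroglucinols and the base-mediated cyclisation of 2-hydroxyaryl ynones to flavones. No stereocentre is formed. The step needs Claisen folding (C4a to C8a) to win over aldol folding (C8 to C4, which would give a resorcylate) and needs the freed C5 enolate oxygen to stay off the triple bond; chelation of the β-dicarbonyl units by divalent magnesium turns the ketones into unreactive enolates, leaves the ester as the only electrophile and holds the C5 oxygen turned toward the C4 oxygen and away from the alkyne. The choice between the two ortho phenols of 9 disappears through the symmetry of the phloroglucinol ring, and six-membered closure is preferred because the five-membered mode would be an anti-Michael attack at the α-carbon without enolate stabilisation.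

Step 5
Reactants: 10 2-(2,4-dimethoxyphenyl)-5,7-dihydroxy-4H-chromen-4-one
Product: 11 2-(2,4-dimethoxyphenyl)-5-hydroxy-7-methoxy-4H-chromen-4-one
Conditions: MeI (1.1 equiv.), K2CO3, acetone, reflux
Reagents that add atoms: iodomethane, CI
Why: Williamson etherification, selective because the C7 hydroxyl is the more acidic, unchelated phenol, whereas the C5 hydroxyl is hydrogen-bonded to the C4 carbonyl and is not alkylated by one equivalent of MeI with a weak base.

Step 6
Reactants: 11 2-(2,4-dimethoxyphenyl)-5-hydroxy-7-methoxy-4H-chromen-4-one
Product: 13 2-(2,4-dimethoxyphenyl)-5,8-dihydroxy-7-methoxy-4H-chromen-4-one, via potassium 8-sulfate ester 12 (not isolated)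
Conditions: K2S2O8, aq. KOH, pyridine, 15 °C; then conc. HCl, 90 °C, under N2
Reagents that add atoms: potassium peroxodisulfate, [K+].[K+].[O-]S(=O)(=O)OOS(=O)(=O)[O-]
Why: Elbs peroxodisulfate oxidation: the C5 phenolate attacks a peroxide oxygen through its para carbon C8 (C6 is only ortho), and the aryl sulfate 12 shields the new oxygen from further oxidation until acid hydrolyses it. Ring A carries the only phenolate, so ring B and the C2–C3 double bond should stay untouched.

Step 7
Reactants: 13 2-(2,4-dimethoxyphenyl)-5,8-dihydroxy-7-methoxy-4H-chromen-4-one
Product: 14 2-(2,4-dimethoxyphenyl)-5-hydroxy-7,8-dimethoxy-4H-chromen-4-one (5-hydroxy-2',4',7,8-tetramethoxyflavone, the target)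
Conditions: MeI (1.1 equiv.), K2CO3 (1.1 equiv.), acetone, rt → 40 °C, under N2
Reagents that add atoms: iodomethane, CI
Why: Williamson etherification of the unchelated, more acidic C8 hydroxyl; the C5 hydroxyl stays hydrogen-bonded to the C4 carbonyl as in step 5, and the inert atmosphere protects the hydroquinone from air oxidation in base.

## Compound list

No compound of the route has a stereocentre.

1 | 1-iodo-2,4-dimethoxybenzene | COc1ccc(I)c(OC)c1 | starting material
2 | propiolic acid (prop-2-ynoic acid) | C#CC(=O)O | starting material
3 | 3-(2,4-dimethoxyphenyl)prop-2-ynoic acid | COc1ccc(C#CC(=O)O)c(OC)c1 | intermediate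
4 | 3-(2,4-dimethoxyphenyl)-N-methoxy-N-methylprop-2-ynamide | COc1ccc(C#CC(=O)N(C)OC)c(OC)c1 | intermediate
5 | 4-hydroxy-6-methyl-2H-pyran-2-one | Cc1cc(O)cc(=O)o1 | starting material
6 | dilithium salt of 5 deprotonated at the 4-hydroxyl and at the methyl carbon (formed in the flask) | [Li+].[Li+].[CH2-]c1cc([O-])cc(=O)o1 | intermediate
7 | 6-[4-(2,4-dimethoxyphenyl)-2-oxobut-3-yn-1-yl]-4-hydroxy-2H-pyran-2-one | O=c1cc(O)cc(CC(=O)C#Cc2ccc(OC)cc2OC)o1 | intermediate
8 | methyl 9-(2,4-dimethoxyphenyl)-3,5,7-trioxonon-8-ynoate (present as its magnesium enolate, formed in the flask) | COC(=O)CC(=O)CC(=O)CC(=O)C#Cc1ccc(OC)cc1OC | intermediate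
9 | 3-(2,4-dimethoxyphenyl)-1-(2,4,6-trihydroxyphenyl)prop-2-yn-1-one (formed in the flask) | COc1ccc(C#CC(=O)c2c(O)cc(O)cc2O)c(OC)c1 | intermediate
10 | 2-(2,4-dimethoxyphenyl)-5,7-dihydroxy-4H-chromen-4-one | COc1ccc(-c2cc(=O)c3c(O)cc(O)cc3o2)c(OC)c1 | intermediate
11 | 2-(2,4-dimethoxyphenyl)-5-hydroxy-7-methoxy-4H-chromen-4-one | COc1ccc(-c2cc(=O)c3c(O)cc(OC)cc3o2)c(OC)c1 | intermediate
12 | potassium 2-(2,4-dimethoxyphenyl)-5-hydroxy-7-methoxy-4-oxo-4H-chromen-8-yl sulfate (formed in the flask) | COc1ccc(-c2cc(=O)c3c(O)cc(OC)c(OS(=O)(=O)[O-])c3o2)c(OC)c1.[K+] | intermediate
13 | 2-(2,4-dimethoxyphenyl)-5,8-dihydroxy-7-methoxy-4H-chromen-4-one | COc1ccc(-c2cc(=O)c3c(O)cc(OC)c(O)c3o2)c(OC)c1 | intermediate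
14 | 2-(2,4-dimethoxyphenyl)-5-hydroxy-7,8-dimethoxy-4H-chromen-4-one (5-hydroxy-2',4',7,8-tetramethoxyflavone) | COc1ccc(-c2cc(=O)c3c(O)cc(OC)c(OC)c3o2)c(OC)c1 | target

## Step count and least certain steps

Total: 7 steps. Longest linear sequence: 7 steps (1 and 2 → 3 → 4 → 7 → 10 → 11 → 13 → 14); 5 enters at step 3.

**Step 4 (key step).** The most likely failure is misfolding of the opened chain. Once methoxide frees the C5 oxygen, oxygen cyclisation of that enolate onto the triple bond (to a 4-pyranone) or aldol-type closure can overtake the slower Claisen closure. In the protic medium the last ring could also close in the five-membered mode. Ring opening of the deprotonated hydroxypyrone may itself be sluggish.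

The fallback takes ring A from a preformed phloroglucinol instead of folding it, sets out from 4 and comes back at 9. 1,3,5-Tris(methoxymethoxy)benzene F1 (from phloroglucinol, MOMCl and i-Pr2NEt) would be lithiated between two of its oxygens with n-BuLi in THF at 0 °C to 2,4,6-tris(methoxymethoxy)phenyllithium F2. Addition of F2 to the amide carbonyl of 4 at −78 °C should give, after work-up, 3-(2,4-dimethoxyphenyl)-1-[2,4,6-tris(methoxymethoxy)phenyl]prop-2-yn-1-one F3. HCl in methanol would remove the three acetals to give 9, and K2CO3 in acetone (aprotic, six-membered closure) would then close 9 to 10.

**Step 3.** The most likely failure is conjugate addition of the soft, delocalised carbanion of 6 to the triple bond of 4 in place of attack at the amide carbonyl. Elimination of formaldehyde from the N-methoxy group by excess amide base, and self-condensation of the released ynone during the quench, are further risks.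

The fallback replaces acylation by addition to an aldehyde followed by oxidation, sets out from 4 and comes back at 7. i-Bu2AlH in THF at −78 °C would reduce 4 to 3-(2,4-dimethoxyphenyl)prop-2-ynal F4. Dianion 6, made from 5 as in step 3, should add 1,2 to the aldehyde at −78 °C to give racemic 6-[4-(2,4-dimethoxyphenyl)-2-hydroxybut-3-yn-1-yl]-4-hydroxy-2H-pyran-2-one F5. MnO2 in CH2Cl2, or Dess–Martin periodinane, would oxidise the propargylic alcohol of F5 to 7.

**Step 6.** The most likely failure is incomplete and unselective oxidation. The chelated C5 phenolate is a weak nucleophile toward peroxodisulfate, so conversion is expected to stall. Long exposure to aqueous base and oxidant can open the pyranone at C2, and the hydroquinone can over-oxidise once the sulfate is hydrolysed.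

The fallback introduces the C8 oxygen by formylation and oxidative rearrangement, sets out from 10 and comes back at 14. Duff formylation (hexamethylenetetramine, AcOH, 100 °C, then aq. HCl) should take place at C8, the position at which 5,7-dihydroxyflavones are generally substituted first, and give 2-(2,4-dimethoxyphenyl)-5,7-dihydroxy-4-oxo-4H-chromene-8-carbaldehyde F6. Dakin oxidation (H2O2, aq. NaOH, 0 °C → rt) would convert the aldehyde into the phenol 2-(2,4-dimethoxyphenyl)-5,7,8-trihydroxy-4H-chromen-4-one F7. MeI (2.2 equiv.) with K2CO3 in acetone would then methylate the two unchelated hydroxyls of F7 and give 14.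

**Step 1.** The most likely failure is loss of CO2 from the arylpropiolate during the coupling, followed by a second coupling of the resulting terminal alkyne. Slow oxidative addition of the electron-rich, ortho-substituted iodide makes this more likely if the temperature has to be raised.

The fallback forms the amide before the C–C bond so that no free acid meets palladium, sets out from 2 (with 1) and comes back at 4. Acid 2 would be coupled with MeNH(OMe)·HCl (DCC, CH2Cl2, −10 °C) to N-methoxy-N-methylprop-2-ynamide F8. Sonogashira coupling of F8 with 1 (PdCl2(PPh3)2, CuI, i-Pr2NEt, THF, rt) should give 4 directly.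

## Further compounds

F1 | step 4 | 1,3,5-tris(methoxymethoxy)benzene | COCOc1cc(OCOC)cc(OCOC)c1
F2 | step 4 | 2,4,6-tris(methoxymethoxy)phenyllithium | [Li]c1c(OCOC)cc(OCOC)cc1OCOC
F3 | step 4 | 3-(2,4-dimethoxyphenyl)-1-[2,4,6-tris(methoxymethoxy)phenyl]prop-2-yn-1-one | COCOc1cc(OCOC)c(C(=O)C#Cc2ccc(OC)cc2OC)c(OCOC)c1
F4 | step 3 | 3-(2,4-dimethoxyphenyl)prop-2-ynal | COc1ccc(C#CC=O)c(OC)c1
F5 | step 3 | racemic 6-[4-(2,4-dimethoxyphenyl)-2-hydroxybut-3-yn-1-yl]-4-hydroxy-2H-pyran-2-one | O=c1cc(O)cc(CC(O)C#Cc2ccc(OC)cc2OC)o1
F6 | step 6 | 2-(2,4-dimethoxyphenyl)-5,7-dihydroxy-4-oxo-4H-chromene-8-carbaldehyde | COc1ccc(-c2cc(=O)c3c(O)cc(O)c(C=O)c3o2)c(OC)c1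
F7 | step 6 | 2-(2,4-dimethoxyphenyl)-5,7,8-trihydroxy-4H-chromen-4-one | COc1ccc(-c2cc(=O)c3c(O)cc(O)c(O)c3o2)c(OC)c1
F8 | step 1 | N-methoxy-N-methylprop-2-ynamide | C#CC(=O)N(C)OC
A1 | alternative 1 | 2-iodo-3,5,6-trimethoxyphenol | COc1cc(OC)c(OC)c(O)c1I
A2 | alternative 1 | 1-ethynyl-2,4-dimethoxybenzene | C#Cc1ccc(OC)cc1OC
A3 | alternative 1 | 2-(2,4-dimethoxyphenyl)-5,7,8-trimethoxy-4H-chromen-4-one | COc1ccc(-c2cc(=O)c3c(OC)cc(OC)c(OC)c3o2)c(OC)c1
A4 | alternative 2 | 1-(3,6-dihydroxy-2,4-dimethoxyphenyl)-3-(2,4-dimethoxyphenyl)propane-1,3-dione | COc1ccc(C(=O)CC(=O)c2c(O)cc(OC)c(O)c2OC)c(OC)c1
A5 | alternative 2 | 2-[3-(2,4-dimethoxyphenyl)-3-oxopropanoyl]-3,5-dimethoxycyclohexa-2,5-diene-1,4-dione | COC1=CC(=O)C(C(=O)CC(=O)c2ccc(OC)cc2OC)=C(OC)C1=O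
A6 | alternative 2 | 2-(2,4-dimethoxyphenyl)-7-methoxy-4H-chromene-4,5,8-trione | COc1ccc(-c2cc(=O)c3c(o2)C(=O)C(OC)=CC3=O)c(OC)c1
A7 | alternative 3 | 3,5-dimethoxy-2-(trimethylsilyl)phenyl trifluoromethanesulfonate | COc1cc(OC)c([Si](C)(C)C)c(OS(=O)(=O)C(F)(F)F)c1
A8 | alternative 3 | 2-(2,4-dimethoxyphenyl)-5,7-dimethoxy-4H-chromen-4-one | COc1ccc(-c2cc(=O)c3c(OC)cc(OC)cc3o2)c(OC)c1
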